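**Plan**

1. Labels: pinane carbons C1–C7 (C1 and C5 bridgeheads, C2 spiro carbon, C6 = CMe2, C7 = CH2); chroman atoms are primed.
2. Retrosynthesis: cut C6'–acyl and C8'–CHO (aromatic substitution), return C7 to C=O, cut C1–C7 and C5–C6 together (keteniminium C5=C7 plus alkene C1=C6), then O1'–C2 (oxidative cyclisation), then C1=C6 (Wittig) and C3'–C4' (aldol).
3. Forward: keto amide + salicylaldehyde → alkenyl phenol → chroman → cyclohexane ring and, last of all, the cyclobutane in one [2+2] → deoxygenation at C7 → formyl, isovaleryl, demethylation.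
4. Enabling feature: in the cyclobutane C1–C6–C5–C7 the CMe2 carbon C6 faces the CH2 carbon C7, and both bridge C1/C5 of the six-membered ring. A CH=CMe2 group on C2 puts cationic character on C6, so an iminium carbon (the future C7) held by the C3–C4–C5 chain bonds to C1 and the bridged bicyclo[3.1.1] skeleton results.
5. Stereochemistry: C2 from a ligand-controlled enantioselective Wacker cyclisation; C1 and C5 from the face selection of the [2+2] under control of C2.

Key step: step 6

Assumption: the sense of induction of the BOXAX ligands is taken over from 2-methylchroman formation, where the (S,S) ligand is taken to give the (2R)-2-methyl series; the chroman needed here has the opposite spatial arrangement at C2, hence the (R,R) ligand, and the antipodal ligand is used should the sense differ for this alkene.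

**Route**

Step 1
Reactants: 1 5-oxohexanoic acid; 2 pyrrolidine
Product: 4 1-(pyrrolidin-1-yl)hexane-1,5-dione, via acyl imidazole 3 (not isolated)
Conditions: CDI, CH2Cl2, rt; then 2, rt
Reagents that add atoms: pyrrolidine 2 (C1CCNC1)
Why: CDI converts the acid into the acyl imidazole 3, which pyrrolidine opens to the tertiary amide (standard amide coupling); the methyl ketone is left as it is because any enamine reverts on aqueous work-up.

Step 2
Reactants: 4 1-(pyrrolidin-1-yl)hexane-1,5-dione; 5 2-hydroxy-4,6-dimethoxybenzaldehyde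
Product: 6 (6E)-7-(2-hydroxy-4,6-dimethoxyphenyl)-1-(pyrrolidin-1-yl)hept-6-ene-1,5-dione
Conditions: NaOH, EtOH/H2O, rt
Reagents that add atoms: 2-hydroxy-4,6-dimethoxybenzaldehyde 5 (COc1cc(O)c(C=O)c(OC)c1)
Why: Claisen–Schmidt (crossed aldol) condensation: the methyl group of the methyl ketone condenses with the non-enolisable aryl aldehyde to the conjugated E-enone, while the tertiary amide is inert to aqueous hydroxide at room temperature.

Step 3
Reactants: 6 (6E)-7-(2-hydroxy-4,6-dimethoxyphenyl)-1-(pyrrolidin-1-yl)hept-6-ene-1,5-dione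
Product: 7 7-(2-hydroxy-4,6-dimethoxyphenyl)-1-(pyrrolidin-1-yl)heptane-1,5-dione
Conditions: H2 (1 atm), Pd/C, EtOAc, rt
Reagents that add atoms: none
Why: Heterogeneous catalytic hydrogenation saturates the conjugated C=C far faster than it touches the dialkyl ketone, the amide or the electron-rich arene, giving the 3-arylpropyl ketone (in equilibrium with its cyclic hemiketal).

Step 4
Reactants: 7 7-(2-hydroxy-4,6-dimethoxyphenyl)-1-(pyrrolidin-1-yl)heptane-1,5-dione; 8 isobutyltriphenylphosphonium bromide
Product: 9 5-[2-(2-hydroxy-4,6-dimethoxyphenyl)ethyl]-7-methyl-1-(pyrrolidin-1-yl)oct-5-en-1-one (E/Z mixture)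
Conditions: KOt-Bu (excess), toluene/THF, 0 °C to 80 °C
Reagents that add atoms: isobutyltriphenylphosphonium bromide 8 (CC(C)C[P+](c1ccccc1)(c1ccccc1)c1ccccc1.[Br-])
Why: Wittig olefination of the dialkyl ketone by the non-stabilised isobutylidene ylide (excess base also covers the phenol) gives the trisubstituted alkene as an E/Z mixture, which is acceptable because the alkene geometry is lost in the next step.

Step 5
Reactants: 9 5-[2-(2-hydroxy-4,6-dimethoxyphenyl)ethyl]-7-methyl-1-(pyrrolidin-1-yl)oct-5-en-1-one
Product: 10 4-[(2R)-5,7-dimethoxy-2-(2-methylprop-1-en-1-yl)-3,4-dihydro-2H-chromen-2-yl]-1-(pyrrolidin-1-yl)butan-1-one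
Conditions: Pd(OCOCF3)2 (10 mol %), (R,R)-Bn-BOXAX [2,2'-bis((4R)-4-benzyl-4,5-dihydrooxazol-2-yl)-1,1'-binaphthyl, 40 mol %], p-benzoquinone, MeOH, 60 °C
Reagents that add atoms: none
Why: Enantioselective Wacker-type oxidative cyclisation: the phenol adds in a 6-exo sense to the alkene bound to chiral divalent palladium, β-hydride elimination (possible only toward the isopropyl CH) gives the 2-methylprop-1-enyl group while benzoquinone reoxidises zerovalent palladium and the excess oxazoline ligand buffers the acid set free, and C2 is set by the ligand-controlled choice of alkene face, both alkene isomers of 9 being expected to give the same centre.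

Step 6
Reactants: 10 4-[(2R)-5,7-dimethoxy-2-(2-methylprop-1-en-1-yl)-3,4-dihydro-2H-chromen-2-yl]-1-(pyrrolidin-1-yl)butan-1-one
Product: 14 (1R,2R,5R)-5',7'-dimethoxy-6,6-dimethylspiro[bicyclo[3.1.1]heptane-2,2'-chromane]-7-one, via O-triflyl iminium triflate 11 (not isolated), via keteniminium triflate 12 (not isolated), via cyclobutaniminium triflate 13 (not isolated)
Conditions: Tf2O (1.05 equiv) added to 10 and 2,4,6-collidine, ClCH2CH2Cl, −30 °C, then reflux at 0.01 M; then aq. NaHCO3, 40 °C
Reagents that add atoms: water (O)
Why: O-Triflation of the amide gives 11, collidine removes an α-proton and triflate leaves to give the keteniminium ion 12, whose central carbon (future C7) is attacked by the CH terminus C1 of the 2-methylprop-1-enyl group so that positive charge builds on the dimethyl-substituted carbon C6, which then closes onto the enamine carbon C5 to give the cyclobutaniminium ion 13, hydrolysed to 14. The closest known reaction type is the intramolecular [2+2] cycloaddition of keteniminium salts (and of ketenes) with trisubstituted alkenes, which gives bridged bicyclo[3.1.1]heptan-6-ones when the distal alkene carbon is the more substituted one and which has served to build pinane-type skeletons. Two rings close in one operation: first the cyclohexane C1–C2–C3–C4–C5–C7 by 6-exo attack of the alkene on the iminium carbon (bond C7–C1), then, as the last ring of the skeleton, the cyclobutane by a four-membered closure of C5 onto the tertiary cationic centre C6. C1 and C5 are tied to each other by the bicycle and are set relative to C2 by the alkene face attacked: in the chair-like six-membered array the aryl ether C–O bond should lie in the alkene plane (outside position, axial) and the chroman CH2 antiperiplanar to the incoming carbon (equatorial), the arrangement favoured for electrophilic attack next to an allylic ether, and this places O1' on the side of the carbonyl bridge and the chroman CH2 on the side of the CMe2 bridge as in the target. The step needs bridged rather than fused regiochemistry, secured by the CMe2 terminus (tertiary against secondary cation) and the three-atom tether; it needs chemoselectivity over arene acylation, secured because the iminium carbon could reach C8' only through an eight-membered ring; and it needs the tertiary allylic aryl ether to survive, for which the medium is kept buffered, dilute and free of excess anhydride.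

Step 7
Reactants: 14 (1R,2R,5R)-5',7'-dimethoxy-6,6-dimethylspiro[bicyclo[3.1.1]heptane-2,2'-chromane]-7-one
Product: 16 (1R,2R,5S)-5',7'-dimethoxy-6,6-dimethylspiro[bicyclo[3.1.1]heptane-2,2'-chromane], via hydrazone 15 (not isolated)
Conditions: N2H4·H2O, diethylene glycol, 130 °C; then KOH, 200 °C
Reagents that add atoms: none
Why: Wolff–Kishner reduction in the Huang-Minlon manner (hydrazone 15, then base-induced loss of N2) is the established way to turn bicyclo[3.1.1]heptan-6-ones into the CH2-bridged pinane skeleton; the ketone is non-enolisable and has no leaving group next to the carbanionic centre, so the three stereocentres are untouched.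

Step 8
Reactants: 16 (1R,2R,5S)-5',7'-dimethoxy-6,6-dimethylspiro[bicyclo[3.1.1]heptane-2,2'-chromane]
Product: 18 (1R,2R,5S)-5',7'-dimethoxy-6,6-dimethylspiro[bicyclo[3.1.1]heptane-2,2'-chromane]-8'-carbaldehyde, via aryl iminium chloride 17 (not isolated)
Conditions: POCl3, DMF, 0 °C to 50 °C; then aq. NaOH, 0 °C
Reagents that add atoms: N,N-dimethylformamide (CN(C)C=O); water (O)
Why: Vilsmeier–Haack formylation of the 1,3,5-trioxygenated ring stops after one substitution (the iminium 17 deactivates the ring) and should choose C8', which is flanked by the tied-back ring oxygen and one methoxy group, over C6', which sits between two methoxy groups whose methyl groups must turn toward it.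

Step 9
Reactants: 18 (1R,2R,5S)-5',7'-dimethoxy-6,6-dimethylspiro[bicyclo[3.1.1]heptane-2,2'-chromane]-8'-carbaldehyde; 19 3-methylbutanoyl chloride (isovaleryl chloride)
Product: 20 (1R,2R,5S)-5',7'-dimethoxy-6,6-dimethyl-6'-(3-methylbutanoyl)spiro[bicyclo[3.1.1]heptane-2,2'-chromane]-8'-carbaldehyde
Conditions: TiCl4, CH2Cl2, −10 °C to rt
Reagents that add atoms: 3-methylbutanoyl chloride 19 (CC(C)CC(=O)Cl)
Why: Friedel–Crafts acylation at the only ring position left, C6', which is still activated by three ortho/para oxygen substituents; TiCl4 is chosen as a Lewis acid that related spiro-pinane chromans are expected to tolerate in aromatic substitution, and partial loss of a methyl group next to a carbonyl would be of no consequence.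

Step 10
Reactants: 20 (1R,2R,5S)-5',7'-dimethoxy-6,6-dimethyl-6'-(3-methylbutanoyl)spiro[bicyclo[3.1.1]heptane-2,2'-chromane]-8'-carbaldehyde
Product: 21 euglobal G3
Conditions: LiCl, DMF, 140 °C; then 1 M HCl
Reagents that add atoms: none
Why: Chloride-mediated demethylation (SN2 at the methyl carbon, with a phenoxide leaving group stabilised by the ortho/para carbonyl groups) cleaves both methyl ethers, whereas the tertiary spiro ether cannot react by SN2 and is not exposed to a strong Lewis acid.

**Compound list**

1 | 5-oxohexanoic acid | CC(=O)CCCC(=O)O | starting material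
2 | pyrrolidine | C1CCNC1 | starting material
3 | 1-(1H-imidazol-1-yl)hexane-1,5-dione (acyl imidazole, not isolated) | CC(=O)CCCC(=O)n1ccnc1 | intermediate
4 | 1-(pyrrolidin-1-yl)hexane-1,5-dione | CC(=O)CCCC(=O)N1CCCC1 | intermediate
5 | 2-hydroxy-4,6-dimethoxybenzaldehyde | COc1cc(O)c(C=O)c(OC)c1 | starting material
6 | (6E)-7-(2-hydroxy-4,6-dimethoxyphenyl)-1-(pyrrolidin-1-yl)hept-6-ene-1,5-dione | COc1cc(O)c(/C=C/C(=O)CCCC(=O)N2CCCC2)c(OC)c1 | intermediate
7 | 7-(2-hydroxy-4,6-dimethoxyphenyl)-1-(pyrrolidin-1-yl)heptane-1,5-dione | COc1cc(O)c(CCC(=O)CCCC(=O)N2CCCC2)c(OC)c1 | intermediate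
8 | isobutyltriphenylphosphonium bromide | CC(C)C[P+](c1ccccc1)(c1ccccc1)c1ccccc1.[Br-] | starting material
9 | 5-[2-(2-hydroxy-4,6-dimethoxyphenyl)ethyl]-7-methyl-1-(pyrrolidin-1-yl)oct-5-en-1-one (E/Z mixture) | COc1cc(O)c(CCC(=CC(C)C)CCCC(=O)N2CCCC2)c(OC)c1 | intermediate
10 | 4-[(2R)-5,7-dimethoxy-2-(2-methylprop-1-en-1-yl)-3,4-dihydro-2H-chromen-2-yl]-1-(pyrrolidin-1-yl)butan-1-one | COc1cc(OC)c2CC[C@@](C=C(C)C)(CCCC(=O)N3CCCC3)Oc2c1 | intermediate
11 | O-triflyl iminium triflate of 10 (amide oxygen triflated, C=N+ to pyrrolidine; not isolated) | COc1cc(OC)c2CC[C@@](C=C(C)C)(CCCC(OS(=O)(=O)C(F)(F)F)=[N+]3CCCC3)Oc2c1.[O-]S(=O)(=O)C(F)(F)F | intermediate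
12 | keteniminium triflate, 1-{4-[(2R)-5,7-dimethoxy-2-(2-methylprop-1-en-1-yl)chroman-2-yl]but-1-en-1-ylidene}pyrrolidinium triflate (not isolated) | COc1cc(OC)c2CC[C@@](C=C(C)C)(CCC=C=[N+]3CCCC3)Oc2c1.[O-]S(=O)(=O)C(F)(F)F | intermediate
13 | cyclobutaniminium triflate, pyrrolidinium ylidene analogue of 14 with the same configuration (not isolated) | COc1cc(OC)c2CC[C@@]3(CC[C@H]4C(=[N+]5CCCC5)[C@@H]3C4(C)C)Oc2c1.[O-]S(=O)(=O)C(F)(F)F | intermediate
14 | (1R,2R,5R)-5',7'-dimethoxy-6,6-dimethylspiro[bicyclo[3.1.1]heptane-2,2'-chromane]-7-one (O1' on the side of the carbonyl bridge) | COc1cc(OC)c2CC[C@@]3(CC[C@H]4C(=O)[C@@H]3C4(C)C)Oc2c1 | intermediate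
15 | hydrazone of 14 (not isolated) | COc1cc(OC)c2CC[C@@]3(CC[C@H]4C(=NN)[C@@H]3C4(C)C)Oc2c1 | intermediate
16 | (1R,2R,5S)-5',7'-dimethoxy-6,6-dimethylspiro[bicyclo[3.1.1]heptane-2,2'-chromane] | COc1cc(OC)c2CC[C@@]3(CC[C@H]4C[C@@H]3C4(C)C)Oc2c1 | intermediate
17 | N,N-dimethyl iminium chloride of aldehyde 18 (not isolated) | COc1cc(OC)c2CC[C@@]3(CC[C@H]4C[C@@H]3C4(C)C)Oc2c1C=[N+](C)C.[Cl-] | intermediate
18 | (1R,2R,5S)-5',7'-dimethoxy-6,6-dimethylspiro[bicyclo[3.1.1]heptane-2,2'-chromane]-8'-carbaldehyde | COc1cc(OC)c2CC[C@@]3(CC[C@H]4C[C@@H]3C4(C)C)Oc2c1C=O | intermediate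
19 | 3-methylbutanoyl chloride (isovaleryl chloride) | CC(C)CC(=O)Cl | starting material
20 | (1R,2R,5S)-5',7'-dimethoxy-6,6-dimethyl-6'-(3-methylbutanoyl)spiro[bicyclo[3.1.1]heptane-2,2'-chromane]-8'-carbaldehyde | COc1c(C(=O)CC(C)C)c(OC)c2CC[C@@]3(CC[C@H]4C[C@@H]3C4(C)C)Oc2c1C=O | intermediate
21 | euglobal G3, (1R,2R,5S)-5',7'-dihydroxy-6,6-dimethyl-6'-(3-methylbutanoyl)spiro[bicyclo[3.1.1]heptane-2,2'-chromane]-8'-carbaldehyde | CC(C)CC(=O)c1c(O)c(C=O)c2c(c1O)CC[C@@]1(CC[C@H]3C[C@@H]1C3(C)C)O2 | target

**Totals and risks**

Total step count: 10. Longest linear sequence: 10 steps (from 1).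

Steps most likely to fail:

Step 6. What may go wrong: attack on the wrong alkene face (the target needs the chroman CH2 next to the CMe2 bridge, the more crowded arrangement), proton loss from the tertiary cation before the second bond forms, or ionisation of the tertiary allylic aryl ether under electrophilic activation. The fallback gives up the late ring closure and takes the four-membered ring from the chiral pool; it sets out from 5 and comes back at 16. Aldehyde 5 is reduced with NaBH4 in MeOH to 2-(hydroxymethyl)-3,5-dimethoxyphenol F1. Heating F1 in an excess of commercial (1S,5S)-(−)-β-pinene (C=C1CC[C@H]2C[C@@H]1C2(C)C) at 160–170 °C in a sealed vessel releases water and the o-quinone methide 3,5-dimethoxy-6-methylidenecyclohexa-2,4-dien-1-one F2. F2 adds to the exocyclic alkene in a hetero-Diels–Alder reaction, with oxygen at the more substituted carbon and from the face away from the CMe2 bridge, to give 16; the route then continues with step 8.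

Step 5. What may go wrong: slow oxypalladation of the hindered trisubstituted alkene, low or reversed face selection, double-bond migration by palladium hydride re-addition, or acid-induced ionisation of the new allylic ether with loss of optical purity. The fallback replaces asymmetric catalysis by a racemic synthesis and resolution; it sets out from 7 and comes back at 10. Ketone 7 is treated with an excess of 2-methylprop-1-enylmagnesium bromide (THF, −78 °C to 0 °C) to give racemic 5-hydroxy-5-[2-(2-hydroxy-4,6-dimethoxyphenyl)ethyl]-7-methyl-1-(pyrrolidin-1-yl)oct-6-en-1-one F3. Catalytic pyridinium p-toluenesulfonate in toluene ionises the tertiary allylic alcohol, and the phenol closes the six-membered ring (cyclodehydration) to the racemic chroman amide F4. Preparative HPLC on a chiral stationary phase separates 10 from its (S)-enantiomer F5.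

Step 8. What may go wrong: attack of the chloroiminium ion at C6' instead of C8', or at both positions. The fallback exchanges the order of the two aromatic substitutions, so that the same intrinsic preference then places the acyl group; it sets out from 16 and comes back at 20. Friedel–Crafts acylation of 16 with 19 (TiCl4, CH2Cl2, −10 °C) gives 1-[(1R,2R,5S)-5',7'-dimethoxy-6,6-dimethylspiro[bicyclo[3.1.1]heptane-2,2'-chroman]-6'-yl]-3-methylbutan-1-one F6. Rieche formylation (Cl2CHOMe, TiCl4, CH2Cl2, −78 °C to 0 °C) at the only free position C8' gives the aryl(chloro)methyl methyl ether F7, which aqueous work-up hydrolyses to 20.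

**Further compounds**

F1 | step 6 | 2-(hydroxymethyl)-3,5-dimethoxyphenol | COc1cc(O)c(CO)c(OC)c1
F2 | step 6 | 3,5-dimethoxy-6-methylidenecyclohexa-2,4-dien-1-one (o-quinone methide) | C=C1C(OC)=CC(OC)=CC1=O
F3 | step 5 | racemic 5-hydroxy-5-[2-(2-hydroxy-4,6-dimethoxyphenyl)ethyl]-7-methyl-1-(pyrrolidin-1-yl)oct-6-en-1-one | COc1cc(O)c(CCC(O)(C=C(C)C)CCCC(=O)N2CCCC2)c(OC)c1
F4 | step 5 | racemic 4-[5,7-dimethoxy-2-(2-methylprop-1-en-1-yl)-3,4-dihydro-2H-chromen-2-yl]-1-(pyrrolidin-1-yl)butan-1-one | COc1cc(OC)c2CCC(C=C(C)C)(CCCC(=O)N3CCCC3)Oc2c1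
F5 | step 5 | 4-[(2S)-5,7-dimethoxy-2-(2-methylprop-1-en-1-yl)-3,4-dihydro-2H-chromen-2-yl]-1-(pyrrolidin-1-yl)butan-1-one (enantiomer of 10) | COc1cc(OC)c2CC[C@](C=C(C)C)(CCCC(=O)N3CCCC3)Oc2c1
F6 | step 8 | 1-[(1R,2R,5S)-5',7'-dimethoxy-6,6-dimethylspiro[bicyclo[3.1.1]heptane-2,2'-chroman]-6'-yl]-3-methylbutan-1-one | COc1c(C(=O)CC(C)C)c(OC)c2CC[C@@]3(CC[C@H]4C[C@@H]3C4(C)C)Oc2c1
F7 | step 8 | 8'-[chloro(methoxy)methyl] derivative of F6 (aryl(chloro)methyl methyl ether) | COc1c(C(=O)CC(C)C)c(OC)c2CC[C@@]3(CC[C@H]4C[C@@H]3C4(C)C)Oc2c1C(Cl)OC
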